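Slowness was where I began: I turned each constant into a time at the charged amounts, to see which steps mattered within 40 s.

free monomer 0.22 M; transfer agent 0.0660 M; initiator 13 mM; impurity 11 mM; time 40 s

    free monomer + initiator → living end + monomer in chains (k1 = 3.01 /M/s)
    initiator + impurity → spent initiator (k2 = 272 /M/s)
    free monomer → decomposition product (k3 = 3.99 × 10⁻⁵ /s)
    free monomer + living end → monomer in chains + living end, rate k4*[living end]*[free monomer] (k4 = 1.35 /M/s)
    living end + transfer agent → dead chain (k5 = 0.189 /M/s)
    free monomer → uncatalysed product (k6 = 0.00165 /s)

- the average divides the monomer in chains by the number of chains begun, living and dead together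
- run time (flask): 40 s

- average number of monomer units in a chain (chains begun, living or dead) at 40 s
- part of the free monomer that has reacted at 40 s

Free monomer would have taken up initiator in 1.51 s, but impurity would have done so in 0.334 s, so impurity was the quicker taker. Impurity slowed as it was used, though, and the two pulls drew level with 2.43 mM of impurity left. Taken as its stopping level, that gave 3.67 mM of chains begun by the competition but 4.43 mM by the initiator balance, so I took their mean, 4.05 mM.

Decomposition, with a half-life of 290 min, was far too slow to count , so I dropped it.

With transfer agent far in excess, its end was pseudo-first-order, and the life of a living end, the mean time before transfer agent ends it, was 80.2 s. Chains began early against that life, so within 40 s each had on average 31.5 s of growing time.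

Uncatalysed loss, growth and chain starts together gave a logarithmic loss of free monomer of 0.257, so I reckoned 22.6% reacted. One starting unit plus growth at the mean free monomer gave 9.23 units per chain.

The forecast gave 9.1 and 22.6%, on the ground: “Impurity and monomer compete for the initiator”.

The simulation gave 9.10 and 22.6%, so my average ran high by 0.124 units.

The flask had not come to rest at 40 s. At 400 s the average chain had reached 18.2 units and the reacted part 68.1%. The life of a living end, applied to the 4.05 mM of chains read at 40.0 s, gave 2.75 × 10⁻⁵ M of living end by then, and the reading was 3.54 × 10⁻⁵ M. Free monomer still stood at 31.9% of its charge, beside 33.9% as uncatalysed product, and its half-life by that step alone was 7.0 min.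

(The numbers stand for no real mixture; the rest is arithmetic.)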